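Late in each earlier run substrate reads near zero and target drifts slowly down, so a late reading is what was made minus what was lost since.

common to all: first nucleophile 0.125 M
- north-west: substrate 0.25 M; second nucleophile 0.375 M; run made earlier
- south-east: substrate 0.25 M; second nucleophile 0.19 M; run made earlier
- south: substrate 0.25 M; second nucleophile 0.28 M; run made earlier
- birch: substrate 0.25 M; second nucleophile 0.375 M; everything together at the start; time 30 min
- maple: substrate 0.25 M; second nucleophile 0.375 M (fed, over 25 min); all else is in the flask from the start; the feed brings no volume worth counting; time 30 min
- cedar: substrate 0.25 M (fed, over 25 min); second nucleophile 0.375 M; all else is in the flask from the start; the feed brings no volume worth counting; time 30 min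

| run | time / min | target / % | substrate / % |
|---|---|---|---|
| north-west | 1.33 | 19.5 | 1.7 |
| north-west | 3.00 | 19.4 | 0 |
| north-west | 8.00 | 20.3 | 0.4 |
| north-west | 20.0 | 17.8 | 0 |
| south-east | 3.00 | 32.0 | 0 |
| south-east | 6.00 | 32.3 | 0.1 |
| south-east | 15.0 | 31.4 | 0 |
| south-east | 40.0 | 30.2 | 0.2 |
| south | 3.00 | 23.2 | 0 |
| south | 6.00 | 23.0 | 0 |
| south | 15.0 | 22.2 | 0 |
| south | 40.0 | 20.4 | 0 |

(scatter of a reading: 0.5 percentage points)

* the flask that comes out highest in amount of target, in percent of the substrate charged, or "all alike" when all lie within 1.5 percentage points (birch / maple / cedar / all alike)
* target at the end, in percent of the substrate charged, birch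
* target at the end, in percent of the substrate charged, maple
* target at the end, in percent of the substrate charged, cedar

- a reading or a percentage of target counts all its forms, free or not

What can target not exceed? Taking one first nucleophile into each target, and with less of it than substrate, the first nucleophile charge caps target, first nucleophile being the limiting reagent between those two. So I define the ceiling C, the first nucleophile charge as a share of the substrate charge, which is 50.0%.

Do the earlier runs reach C? No: the south-east run reads 32.0% and the north-west run, with more second nucleophile, 19.5%, so I take second nucleophile as a competitor of first nucleophile.

Then how does maple fare? The feed holds second nucleophile back, so I start maple at C. Second nucleophile must still take the other 0.125 M of substrate, which uses the feed up to 8.33 min. On this reckoning it then piles up to D, the second nucleophile left over, of 0.250 M when the feed ends.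

But what does that excess cost? The north-west readings of target, from first to last, give a first-order loss rate k of about 0.00489 min⁻¹ with about 0.174 M of second nucleophile left over. Taking the loss as proportional to second nucleophile, maple's exposure equals 19.2 min of north-west time. My own reckoning for maple, with t that exposure, is therefore C e^(-k t) = 45.5%. It is rough, since the drop read is 1.7 percentage points against a scatter of 0.5 points per reading.

And the ranking? Birch repeats the north-west run, last read at 17.8%, and maple's reckoned value stands above it. I put cedar near birch, since both nucleophiles stand together there.

The forecast names maple, with birch 17.3%, maple 45% and cedar 17.5%, holding that “second nucleophile stays scarce early, so first nucleophile takes substrate almost completely”.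

The flasks give 15.8% for birch, 43.0% for maple and 13.0% for cedar, so maple comes out highest.

    substrate → intermediate (k = 0.0500 s⁻¹)
    crystals ⇌ target, rate k2*(cs2 - [target]) while solid is left; crystals form when [target] > cs2 (solubility = 0.110 M, k = 0.180 s⁻¹)
    first nucleophile ⇌ dormant form (K = 4.80, k = 0.100 s⁻¹)
    second nucleophile + intermediate → other capture product (k = 1.10 M⁻¹ s⁻¹)
    first nucleophile + intermediate → target (k = 2.80 M⁻¹ s⁻¹)
    second nucleophile + target → over-reaction product (k = 8.20 × 10⁻⁴ M⁻¹ s⁻¹)

In maple, target and over-reaction product together make 49.9%, level with C. The neighbour is cedar with 0.094 M of second nucleophile. C stays 50.0%, and that second nucleophile can take 37.6% of the substrate charged, which leaves 12.4% for neither nucleophile. In that neighbour, target comes to 49.5%, other capture product to 37.2%, and intermediate still stands at 12.9%.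

(Readings and results are simulated with constants of no real substance; the scatter is artificial.)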